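**Retrosynthetic overview**

1. Locants: the styryl-bearing dihydrobenzofuran is O1, C2, C3, C3a, C4–C7, C7a (benzo ring B, furan ring C; ring A is the styryl aryl, ring D the aryl on C2); the second one is O1'–C7a' (benzo ring E, furan ring F; ring G on C2', ring H on C3'). Target 29 ⇐ octamethyl ether 28 by O-demethylation.
2. Ring C is cut across C2–C3 and O1–C7a: 28 ⇐ diarylmethane 24 + 4-methoxybenzaldehyde 25, joined in one anionic addition/ipso-substitution in which an (R)-p-tolylsulfinyl group on C7a is the leaving group.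
3. Enabling feature: C3 is a doubly benzylic CH between rings B and E, and C3a lies between two oxygen-bearing carbons (C4, C7a). A sulfinyl group standing in for O1 at C7a therefore directs lithiation to C3a, acidifies and shields C3–H, and leaves as sulfenate when the C2 alkoxide closes on C7a (same pattern at C3'/C3a'/C7a').
4. 24 ⇐ Negishi coupling (C3–C3a) of zincated stilbene sulfoxide 21 with benzylic bromide 14; 14 ⇐ the same annulation (ring F, antipodal sulfur) on 9 + aldehyde 10; 21 ⇐ Horner–Wadsworth–Emmons stilbene 18.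
5. Ring order: all benzene rings are bought; ring F is closed first (step 4), ring C last (step 9).

Key step: step 9

Assumption: the sense of 1,4-induction by sulfur is taken to be (S)-sulfur → (S)-C3' (step 4) and (R)-sulfur → (R)-C3 (step 9); if it is the opposite, sulfinates 3 and 19 are exchanged between steps 2 and 7 and nothing else changes.

**Route**

Step 1
Reactants: 1 (3-bromo-5-methoxyphenyl)methanol
Product: 2 [(3-bromo-5-methoxyphenyl)methoxy](tert-butyl)dimethylsilane
Conditions: TBSCl, imidazole, DMF, 25 °C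
Reagents that add atoms: tert-butyldimethylsilyl chloride (TBSCl), CC(C)(C)[Si](C)(C)Cl
Why: Imidazole-promoted silyl ether formation masks the primary alcohol against the later organometallics and leaves a handle that step 5 turns into the benzylic bromide.

Step 2
Reactants: 2 [(3-bromo-5-methoxyphenyl)methoxy](tert-butyl)dimethylsilane; 3 (1R,2S,5R)-menthyl (S)-4-methylbenzenesulfinate
Product: 5 tert-butyl({3-methoxy-5-[(S)-4-methylbenzenesulfinyl]phenyl}methoxy)dimethylsilane, via arylmagnesium bromide 4 (not isolated)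
Conditions: Mg, LiCl, THF, 25 °C; then 3, THF, −40 → 0 °C
Reagents that add atoms: none
Why: Andersen sulfoxide synthesis, in which the aryl Grignard reagent displaces mentholate at sulfur with inversion and so sets the (S)-sulfur stereocentre.

Step 3
Reactants: 5 tert-butyl({3-methoxy-5-[(S)-4-methylbenzenesulfinyl]phenyl}methoxy)dimethylsilane; 6 1-(bromomethyl)-3,5-dimethoxybenzene
Product: 9 tert-butyl({4-[(3,5-dimethoxyphenyl)methyl]-3-methoxy-5-[(S)-4-methylbenzenesulfinyl]phenyl}methoxy)dimethylsilane, via ortho-lithiated sulfoxide 7 (not isolated), via arylzinc chloride 8 (not isolated)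
Conditions: LiN(iPr)2, THF, −78 °C; ZnCl2, −78 → 0 °C; 6, Pd(OAc)2 (cat.), SPhos (cat.), THF, 40 °C
Reagents that add atoms: none
Why: Directed ortho-metalation at the C–H flanked by the sulfinyl and methoxy groups (the future C3a') followed by Negishi coupling with the benzylic bromide, the switch to zinc keeping the organometallic from deprotonating the acidic diarylmethane product.

Step 4
Reactants: 9 tert-butyl({4-[(3,5-dimethoxyphenyl)methyl]-3-methoxy-5-[(S)-4-methylbenzenesulfinyl]phenyl}methoxy)dimethylsilane; 10 3,4-dimethoxybenzaldehyde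
Product: 13 tert-butyl{[(2S,3S)-2-(3,4-dimethoxyphenyl)-3-(3,5-dimethoxyphenyl)-4-methoxy-2,3-dihydro-1-benzofuran-6-yl]methoxy}dimethylsilane, via diarylmethyllithium 11 (not isolated), via lithium alkoxide 12 (not isolated)
Conditions: LiN(iPr)2 (1.05 equiv), THF, −78 °C; 10, −78 °C; DMPU, −78 → 25 °C
Reagents that add atoms: none
Why: Proposed new method: the lithium-chelated ortho-sulfinyl diarylmethyl carbanion 11 should add to aldehyde 10 on the face fixed by the sulfur stereocentre (this sets C3'; C2' is expected trans and is otherwise equilibrated in step 10), and alkoxide 12 should then displace the p-tolylsulfinyl group at C7a' by 5-exo ipso-SNAr with loss of p-toluenesulfenate, the oxygen counterpart of the known one-pot addition/sulfinyl displacement of 2-(p-tolylsulfinyl)alkylbenzyl carbanions with imines that gives indolines.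

Step 5
Reactants: 13 tert-butyl{[(2S,3S)-2-(3,4-dimethoxyphenyl)-3-(3,5-dimethoxyphenyl)-4-methoxy-2,3-dihydro-1-benzofuran-6-yl]methoxy}dimethylsilane
Product: 14 (2S,3S)-6-(bromomethyl)-2-(3,4-dimethoxyphenyl)-3-(3,5-dimethoxyphenyl)-4-methoxy-2,3-dihydro-1-benzofuran
Conditions: Ph3PBr2, CH2Cl2, 0 → 25 °C
Reagents that add atoms: triphenylphosphine dibromide, BrP(Br)(c1ccccc1)(c1ccccc1)c1ccccc1
Why: Appel-type conversion of a silyl ether into a bromide (bromophosphonium activation of the ether oxygen, then SN2 attack of bromide at the primary benzylic carbon), which leaves both stereocentres untouched.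

Step 6
Reactants: 15 3-bromo-5-methoxybenzaldehyde; 16 diethyl [(4-methoxyphenyl)methyl]phosphonate
Product: 18 1-bromo-3-methoxy-5-[(E)-2-(4-methoxyphenyl)ethenyl]benzene, via phosphonate carbanion 17 (not isolated)
Conditions: KOtBu, THF, 0 → 25 °C
Reagents that add atoms: none
Why: Horner–Wadsworth–Emmons olefination of a non-enolisable aldehyde with a benzylphosphonate anion, which sets the (E)-alkene.

Step 7
Reactants: 18 1-bromo-3-methoxy-5-[(E)-2-(4-methoxyphenyl)ethenyl]benzene; 19 (1S,2R,5S)-menthyl (R)-4-methylbenzenesulfinate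
Product: 21 1-methoxy-3-[(E)-2-(4-methoxyphenyl)ethenyl]-5-[(R)-4-methylbenzenesulfinyl]benzene, via arylmagnesium bromide 20 (not isolated)
Conditions: Mg, LiCl, THF, 25 °C; then 19, THF, −40 → 0 °C
Reagents that add atoms: none
Why: Andersen sulfoxide synthesis with the enantiomeric sulfinate, inversion at sulfur setting the (R)-sulfur stereocentre while the stilbene is inert to the Grignard reagent.

Step 8
Reactants: 21 1-methoxy-3-[(E)-2-(4-methoxyphenyl)ethenyl]-5-[(R)-4-methylbenzenesulfinyl]benzene; 14 (2S,3S)-6-(bromomethyl)-2-(3,4-dimethoxyphenyl)-3-(3,5-dimethoxyphenyl)-4-methoxy-2,3-dihydro-1-benzofuran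
Product: 24 (2S,3S)-2-(3,4-dimethoxyphenyl)-3-(3,5-dimethoxyphenyl)-4-methoxy-6-({2-methoxy-4-[(E)-2-(4-methoxyphenyl)ethenyl]-6-[(R)-4-methylbenzenesulfinyl]phenyl}methyl)-2,3-dihydro-1-benzofuran, via ortho-lithiated sulfoxide 22 (not isolated), via arylzinc chloride 23 (not isolated)
Conditions: LiN(iPr)2, THF, −78 °C; ZnCl2, −78 → 0 °C; 14, Pd(OAc)2 (cat.), SPhos (cat.), THF, 40 °C
Reagents that add atoms: none
Why: The same directed ortho-metalation/Negishi coupling as in step 3 joins the two halves at C3–C3a, and the mild arylzinc reagent does not touch ring F of the bromide.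

Step 9
Reactants: 24 (2S,3S)-2-(3,4-dimethoxyphenyl)-3-(3,5-dimethoxyphenyl)-4-methoxy-6-({2-methoxy-4-[(E)-2-(4-methoxyphenyl)ethenyl]-6-[(R)-4-methylbenzenesulfinyl]phenyl}methyl)-2,3-dihydro-1-benzofuran; 25 4-methoxybenzaldehyde
Product: 28 (2R,3R)-3-[(2S,3S)-2-(3,4-dimethoxyphenyl)-3-(3,5-dimethoxyphenyl)-4-methoxy-2,3-dihydro-1-benzofuran-6-yl]-4-methoxy-2-(4-methoxyphenyl)-6-[(E)-2-(4-methoxyphenyl)ethenyl]-2,3-dihydro-1-benzofuran, via diarylmethyllithium 26 (not isolated), via lithium alkoxide 27 (not isolated)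
Conditions: LiN(iPr)2 (1.05 equiv), THF, −78 °C; 25, −78 °C; DMPU, −78 → 25 °C
Reagents that add atoms: none
Why: Proposed new method: LiN(iPr)2 removes the C3 proton of 24, which the ortho-sulfinyl group makes by far the most acidic C–H and holds in a C3–Li···O–S chelate; carbanion 26 adds to aldehyde 25 (C2–C3 bond) to give alkoxide 27, whose oxygen attacks the sulfinyl-bearing carbon C7a and expels p-toluenesulfenate (O1–C7a bond), an anionic ipso-SNAr. The closest known reaction is the one-pot addition of 2-(p-tolylsulfinyl)alkylbenzyl carbanions to imines followed by displacement of the sulfinyl group by the nitrogen anion, which gives 2,3-disubstituted indolines; here oxygen takes the place of nitrogen and a diarylmethyl carbanion that of an alkylbenzyl one. Ring C closes by 5-exo-trig addition of the alkoxide to C7a followed by loss of the sulfur leaving group. C3 is set by the sulfur stereocentre through the chelated carbanion; C2 is expected trans to C3 because the anti aldolate cyclises with the two aryl groups on opposite faces, and a cis epimer would be corrected in step 10. The step needs deprotonation at C3 in preference to C3'–H of ring F (which would open ring F by β-elimination) and substitution at C7a only: the first is secured by the sulfinyl group on ring B and one equivalent of base at −78 °C, the second by C4 carrying a methoxy group that is no leaving group.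

Step 10
Reactants: 28 (2R,3R)-3-[(2S,3S)-2-(3,4-dimethoxyphenyl)-3-(3,5-dimethoxyphenyl)-4-methoxy-2,3-dihydro-1-benzofuran-6-yl]-4-methoxy-2-(4-methoxyphenyl)-6-[(E)-2-(4-methoxyphenyl)ethenyl]-2,3-dihydro-1-benzofuran
Product: 29 (2R,3R)-3-[(2S,3S)-2-(3,4-dihydroxyphenyl)-3-(3,5-dihydroxyphenyl)-4-hydroxy-2,3-dihydro-1-benzofuran-6-yl]-2-(4-hydroxyphenyl)-6-[(E)-2-(4-hydroxyphenyl)ethenyl]-2,3-dihydro-1-benzofuran-4-ol (CNP0107857.3)
Conditions: BBr3, CH2Cl2, −78 → 0 °C; then H2O
Reagents that add atoms: none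
Why: Lewis-acid cleavage of the eight aryl methyl ethers with BBr3, under which the reversible ionisation of the para-oxygenated benzylic C2–O1 and C2'–O1' bonds should bring any cis isomer to the trans rings while C3 and C3' stay fixed.

**Compound list**

1 | (3-bromo-5-methoxyphenyl)methanol | COc1cc(Br)cc(CO)c1 | starting material
2 | [(3-bromo-5-methoxyphenyl)methoxy](tert-butyl)dimethylsilane | COc1cc(Br)cc(CO[Si](C)(C)C(C)(C)C)c1 | intermediate
3 | (1R,2S,5R)-menthyl (S)-4-methylbenzenesulfinate | C[C@@H]1CC[C@H]([C@@H](C1)O[S@](=O)c1ccc(C)cc1)C(C)C | starting material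
4 | {3-[(tert-butyldimethylsilyloxy)methyl]-5-methoxyphenyl}magnesium bromide | COc1cc([Mg]Br)cc(CO[Si](C)(C)C(C)(C)C)c1 | intermediate
5 | tert-butyl({3-methoxy-5-[(S)-4-methylbenzenesulfinyl]phenyl}methoxy)dimethylsilane | COc1cc(cc(CO[Si](C)(C)C(C)(C)C)c1)[S@@](=O)c1ccc(C)cc1 | intermediate
6 | 1-(bromomethyl)-3,5-dimethoxybenzene | COc1cc(CBr)cc(OC)c1 | starting material
7 | 5 lithiated at the ring carbon between the methoxy and sulfinyl groups | COc1cc(CO[Si](C)(C)C(C)(C)C)cc([S@@](=O)c2ccc(C)cc2)c1[Li] | intermediate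
8 | the corresponding arylzinc chloride | COc1cc(CO[Si](C)(C)C(C)(C)C)cc([S@@](=O)c2ccc(C)cc2)c1[Zn]Cl | intermediate
9 | tert-butyl({4-[(3,5-dimethoxyphenyl)methyl]-3-methoxy-5-[(S)-4-methylbenzenesulfinyl]phenyl}methoxy)dimethylsilane | COc1cc(CO[Si](C)(C)C(C)(C)C)cc([S@@](=O)c2ccc(C)cc2)c1Cc1cc(OC)cc(OC)c1 | intermediate
10 | 3,4-dimethoxybenzaldehyde | COc1ccc(C=O)cc1OC | starting material
11 | 9 lithiated at the diarylmethane carbon (future C3') | COc1cc(CO[Si](C)(C)C(C)(C)C)cc([S@@](=O)c2ccc(C)cc2)c1C([Li])c1cc(OC)cc(OC)c1 | intermediate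
12 | lithium (1S,2S)-1-(3,4-dimethoxyphenyl)-2-(3,5-dimethoxyphenyl)-2-{4-[(tert-butyldimethylsilyloxy)methyl]-2-methoxy-6-[(S)-4-methylbenzenesulfinyl]phenyl}ethan-1-olate | COc1cc(CO[Si](C)(C)C(C)(C)C)cc([S@@](=O)c2ccc(C)cc2)c1[C@@H]([C@H](O[Li])c1ccc(OC)c(OC)c1)c1cc(OC)cc(OC)c1 | intermediate
13 | tert-butyl{[(2S,3S)-2-(3,4-dimethoxyphenyl)-3-(3,5-dimethoxyphenyl)-4-methoxy-2,3-dihydro-1-benzofuran-6-yl]methoxy}dimethylsilane | CC(C)(C)[Si](C)(C)OCc1cc(OC)c2c(c1)O[C@H](c1ccc(OC)c(OC)c1)[C@H]2c1cc(OC)cc(OC)c1 | intermediate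
14 | (2S,3S)-6-(bromomethyl)-2-(3,4-dimethoxyphenyl)-3-(3,5-dimethoxyphenyl)-4-methoxy-2,3-dihydro-1-benzofuran | BrCc1cc(OC)c2c(c1)O[C@H](c1ccc(OC)c(OC)c1)[C@H]2c1cc(OC)cc(OC)c1 | intermediate
15 | 3-bromo-5-methoxybenzaldehyde | COc1cc(Br)cc(C=O)c1 | starting material
16 | diethyl [(4-methoxyphenyl)methyl]phosphonate | CCOP(=O)(Cc1ccc(OC)cc1)OCC | starting material
17 | potassium salt of the carbanion of 16 | [K+].CCOP(=O)(OCC)[CH-]c1ccc(OC)cc1 | intermediate
18 | 1-bromo-3-methoxy-5-[(E)-2-(4-methoxyphenyl)ethenyl]benzene | COc1ccc(/C=C/c2cc(Br)cc(OC)c2)cc1 | intermediate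
19 | (1S,2R,5S)-menthyl (R)-4-methylbenzenesulfinate | C[C@H]1CC[C@@H]([C@H](C1)O[S@@](=O)c1ccc(C)cc1)C(C)C | starting material
20 | {3-methoxy-5-[(E)-2-(4-methoxyphenyl)ethenyl]phenyl}magnesium bromide | COc1ccc(/C=C/c2cc([Mg]Br)cc(OC)c2)cc1 | intermediate
21 | 1-methoxy-3-[(E)-2-(4-methoxyphenyl)ethenyl]-5-[(R)-4-methylbenzenesulfinyl]benzene | COc1ccc(/C=C/c2cc(OC)cc(c2)[S@](=O)c2ccc(C)cc2)cc1 | intermediate
22 | 21 lithiated at the ring carbon between the methoxy and sulfinyl groups | COc1ccc(/C=C/c2cc(OC)c([Li])c(c2)[S@](=O)c2ccc(C)cc2)cc1 | intermediate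
23 | the corresponding arylzinc chloride | COc1ccc(/C=C/c2cc(OC)c([Zn]Cl)c(c2)[S@](=O)c2ccc(C)cc2)cc1 | intermediate
24 | (2S,3S)-2-(3,4-dimethoxyphenyl)-3-(3,5-dimethoxyphenyl)-4-methoxy-6-({2-methoxy-4-[(E)-2-(4-methoxyphenyl)ethenyl]-6-[(R)-4-methylbenzenesulfinyl]phenyl}methyl)-2,3-dihydro-1-benzofuran | COc1ccc(/C=C/c2cc(OC)c(Cc3cc(OC)c4c(c3)O[C@H](c3ccc(OC)c(OC)c3)[C@H]4c3cc(OC)cc(OC)c3)c(c2)[S@](=O)c2ccc(C)cc2)cc1 | intermediate
25 | 4-methoxybenzaldehyde | COc1ccc(C=O)cc1 | starting material
26 | 24 lithiated at the diarylmethane carbon (future C3) | COc1ccc(/C=C/c2cc(OC)c(C([Li])c3cc(OC)c4c(c3)O[C@H](c3ccc(OC)c(OC)c3)[C@H]4c3cc(OC)cc(OC)c3)c(c2)[S@](=O)c2ccc(C)cc2)cc1 | intermediate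
27 | lithium (1R,2R)-alkoxide from addition of 26 to 25 (C2–O–Li, C3 bearing ring B with its sulfinyl group and ring E) | COc1ccc(/C=C/c2cc(OC)c([C@H]([C@@H](O[Li])c3ccc(OC)cc3)c3cc(OC)c4c(c3)O[C@H](c3ccc(OC)c(OC)c3)[C@H]4c3cc(OC)cc(OC)c3)c(c2)[S@](=O)c2ccc(C)cc2)cc1 | intermediate
28 | (2R,3R)-3-[(2S,3S)-2-(3,4-dimethoxyphenyl)-3-(3,5-dimethoxyphenyl)-4-methoxy-2,3-dihydro-1-benzofuran-6-yl]-4-methoxy-2-(4-methoxyphenyl)-6-[(E)-2-(4-methoxyphenyl)ethenyl]-2,3-dihydro-1-benzofuran | COc1ccc(/C=C/c2cc(OC)c3c(c2)O[C@@H](c2ccc(OC)cc2)[C@@H]3c2cc(OC)c3c(c2)O[C@H](c2ccc(OC)c(OC)c2)[C@H]3c2cc(OC)cc(OC)c2)cc1 | intermediate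
29 | (2R,3R)-3-[(2S,3S)-2-(3,4-dihydroxyphenyl)-3-(3,5-dihydroxyphenyl)-4-hydroxy-2,3-dihydro-1-benzofuran-6-yl]-2-(4-hydroxyphenyl)-6-[(E)-2-(4-hydroxyphenyl)ethenyl]-2,3-dihydro-1-benzofuran-4-ol | Oc1ccc(/C=C/c2cc(O)c3c(c2)O[C@@H](c2ccc(O)cc2)[C@@H]3c2cc(O)c3c(c2)O[C@H](c2ccc(O)c(O)c2)[C@H]3c2cc(O)cc(O)c2)cc1 | target

**Step count**

Total: 10 steps. Longest linear sequence: 8 steps (1, 2, 3, 4, 5, 8, 9, 10); steps 6 and 7 form the second branch.

**Steps most likely to fail**

1. Step 9 (proposed new method). The alkoxide may attack sulfur instead of C7a, which would transfer the sulfinyl group and cleave the carbon–sulfur bond without ring closure. Retro-addition of the aldolate before ring closure would erode the facial control at C3. Proton abstraction at C3' could open ring F by β-elimination. The fallback uses known chemistry, sets out from 24 and comes back at 28. 24 is deprotonated with LiN(iPr)2 in THF at −78 °C, aldehyde 25 is added and the mixture is quenched cold with aqueous NH4Cl, so that the adduct is isolated as sulfinyl carbinol F1 (addition of 2-(p-tolylsulfinyl)benzyl carbanions to aldehydes is established; C3 is set as in the main route). Excess PhLi in THF at −78 °C then removes the sulfinyl group by sulfoxide–lithium exchange, and trapping of the aryllithium with 1,2-diiodoethane gives iodo carbinol F2. Intramolecular Ullmann etherification (copper iodide CuI, 1,10-phenanthroline, Cs2CO3, toluene, 110 °C) closes ring C and returns 28.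

2. Step 4 (proposed new method). The same processes can go wrong on the simpler substrate: attack at sulfur in place of ipso-substitution, and retro-addition with loss of facial control at C3'. The fallback sets out from 9 and comes back at 13. Deprotonation of 9, addition of aldehyde 10 and a cold quench give sulfinyl carbinol F3. PhLi exchange and iodination with 1,2-diiodoethane give iodo carbinol F4. Ullmann etherification under the conditions above closes ring F and returns 13.

3. Step 10. Under the Lewis acid the benzylic C2–O1 and C2'–O1' bonds can ionise and be captured by a neighbouring electron-rich ring instead of re-closing; HBr can add to the stilbene; and the hindered methyl ethers at C4 and C4' may be cleaved incompletely. The fallback sets out from 28 and comes back at 29 without passing through a new isolated compound (F0). It replaces Lewis-acid cleavage by nucleophilic O-demethylation with LiPPh2 in THF at 25–60 °C followed by mild acidic work-up. If cis epimers remain, a short separate exposure of the polyphenol to trifluoroacetic acid in CH2Cl2 would equilibrate C2 and C2'.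

**Further compounds**

F1 | step 9 | (1R,2R)-sulfinyl carbinol, the protonated form of 27 | COc1ccc(/C=C/c2cc(OC)c([C@H]([C@@H](O)c3ccc(OC)cc3)c3cc(OC)c4c(c3)O[C@H](c3ccc(OC)c(OC)c3)[C@H]4c3cc(OC)cc(OC)c3)c(c2)[S@](=O)c2ccc(C)cc2)cc1
F2 | step 9 | iodo carbinol, F1 with iodine in place of the sulfinyl group at C7a | COc1ccc(/C=C/c2cc(OC)c([C@H]([C@@H](O)c3ccc(OC)cc3)c3cc(OC)c4c(c3)O[C@H](c3ccc(OC)c(OC)c3)[C@H]4c3cc(OC)cc(OC)c3)c(I)c2)cc1
F3 | step 4 | (1S,2S)-sulfinyl carbinol, the protonated form of 12 | COc1cc(CO[Si](C)(C)C(C)(C)C)cc([S@@](=O)c2ccc(C)cc2)c1[C@@H]([C@H](O)c1ccc(OC)c(OC)c1)c1cc(OC)cc(OC)c1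
F4 | step 4 | iodo carbinol, F3 with iodine in place of the sulfinyl group at C7a' | COc1cc(CO[Si](C)(C)C(C)(C)C)cc(I)c1[C@@H]([C@H](O)c1ccc(OC)c(OC)c1)c1cc(OC)cc(OC)c1
F0 | step 10 | none | none
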